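(The earlier runs and the new flask were generated by integration from invented constants, noise included.)

The ochre run, with half the initiator of the blue run, reads 78.2 % free monomer at 8.00 h, and blue reads 78.2 % at 4.00 h, so the two agree at equal initiator times time.

| setting | blue | ochre | flask |
|---|---|---|---|
| free monomer | 0.80 M | 0.80 M | 0.80 M |
| initiator | 20 mM | 10 mM | 20 mM |
| remark | the very flask that is asked about, followed so far | run made earlier |  |
| time |  |  | 8.0 h |

| run | time / h | monomer in chains / % | free monomer / % |
|---|---|---|---|
| blue | 0.333 | 3.0 | 99.4 |
| blue | 0.667 | 4.4 | 94.0 |
| blue | 1.50 | 9.3 | 89.0 |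
| blue | 4.00 | 20.5 | 78.2 |
| ochre | 2.00 | 6.9 | 92.7 |
| ochre | 4.00 | 13.3 | 88.7 |
| ochre | 6.00 | 16.7 | 80.7 |
| ochre | 8.00 | 22.2 | 78.2 |

(standard deviation of a reading: 1 percentage point)

- the average divides the monomer in chains by the number of chains begun, living and dead together
- the numbers in the tables scatter with a standard deviation of 1 percentage point
- the earlier runs do not show the number of chains; that part of a forecast is a guess

- average number of monomer units in a chain (chains begun, living or dead) at 8.0 h
- part of the free monomer that has reacted at 8.0 h

I follow one unit of monomer in the asked flask. If each initiator begins one chain, which these runs do not show, the average chain is the charge ratio [free monomer]/[initiator], 40.0, the units on offer per chain, times the chance that a unit stands in a chain. If a unit outlasts each 4.00 h with the chance blue reads, I reckon 38.8 % reacted at 8.0 h and, with all of that in chains, 15.5 units per chain. The forecast is lower: 36.5 % and 15 units, “allowing for slight deceleration”.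

The flask gives 34.0 % reacted and 13.4 units per chain, both lower than the forecast and both right within the tolerance.

    free monomer + initiator → living end + monomer in chains (k = 0.0820 M⁻¹ min⁻¹)
    free monomer + living end → monomer in chains + living end, rate k2*[living end]*[free monomer] (k = 0.0988 M⁻¹ min⁻¹)
    monomer in chains + living end → free monomer + living end, rate k3*[living end] as long as [monomer in chains] is above zero (k = 0.0330 min⁻¹)
    living end + monomer in chains → dead end (k = 0.00352 M⁻¹ min⁻¹)

At 8.00 h this flask has less of its initiator left, 0 %, than of its free monomer, 66 %. Its 40.0 units on offer, with 33.4 % of the charge in chains, give 13.4 units, so a chain holds about a third of its offer. The neighbour charged with 0.080 M of initiator offers 10.0 units per chain. With 51.5 % in chains, that reckons to 5.15 units, and its result is 5.15 units per chain, with 55.7 % of its free monomer reacted.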